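**Strategy.** Everything rests on the C4–C4a bond of the trimethylisochroman core common to both halves (isochroman numbering). C4a lies meta to O6 and O8 and cannot be alkylated directly, but its neighbour C8a is para to O6 and ortho to O8. C4 is therefore first joined to C8a by ipso-alkylation, giving a 2-oxaspiro[4.5]decadienone whose five-membered ether ring (C8a, C1, O2, C3, C4) carries both stereocentres, taken from (2R,3R)-butane-2,3-diol. The key step, an acid-induced dienone–phenol 1,2-shift of C4 from C8a to C4a, expands that ring to the pyran and rearomatises the carbocycle in one operation. Dehydrogenation of one monomer and a methylene link finish the dimer.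

Key step: step 7

Remark: isochroman numbering (C1, O2, C3, C4, C4a, C5–C8, C8a) is used for all precursors; the spiro carbon of 10 is formed without control and written without configuration because step 7 removes it; 12 and 15 are written as the 6-hydroxy-8-oxo tautomers.

**Step 1**
Reactants: 1 4-methylresorcinol
Product: 3 2,4-dihydroxy-5-methylbenzaldehyde, via iminium chloride 2 (not isolated)
Conditions: POCl3, DMF, MeCN, 0 °C → rt; then H2O, 50 °C
Reagents that add atoms: N,N-dimethylformamide (CN(C)C=O); water (O)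
Why: Vilsmeier–Haack formylation should go to the ring carbon para to one hydroxyl and ortho to the other, the position between the two hydroxyls being more hindered, and the iminium salt is hydrolysed when water is added.

**Step 2**
Reactants: 3 2,4-dihydroxy-5-methylbenzaldehyde
Product: 4 2,4-bis[(tert-butyldimethylsilyl)oxy]-5-methylbenzaldehyde
Conditions: TBSCl (2.4 equiv), imidazole, DMF, rt
Reagents that add atoms: tert-butyldimethylsilyl chloride (CC(C)(C)[Si](C)(C)Cl)
Why: Standard silylation caps both phenols so that the hydride step and the alcohol bromination meet no acidic OH, and both caps fall to fluoride in step 6.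

**Step 3**
Reactants: 4 2,4-bis[(tert-butyldimethylsilyl)oxy]-5-methylbenzaldehyde; 5 (2R,3R)-butane-2,3-diol
Product: 6 (4R,5R)-2-{2,4-bis[(tert-butyldimethylsilyl)oxy]-5-methylphenyl}-4,5-dimethyl-1,3-dioxolane
Conditions: PPTS (cat.), toluene, reflux, Dean–Stark trap
Reagents that add atoms: none
Why: Acid-catalysed acetalisation driven by removal of water leaves both carbinol centres of 5 untouched, and because 5 is C2-symmetric the acetal carbon is not a stereocentre.

**Step 4**
Reactants: 6 (4R,5R)-2-{2,4-bis[(tert-butyldimethylsilyl)oxy]-5-methylphenyl}-4,5-dimethyl-1,3-dioxolane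
Product: 7 (2R,3R)-3-({2,4-bis[(tert-butyldimethylsilyl)oxy]-5-methylphenyl}methoxy)butan-2-ol
Conditions: i-Bu2AlH (3 equiv), CH2Cl2, −78 → 0 °C; aqueous potassium sodium tartrate
Reagents that add atoms: none
Why: Reductive acetal opening (aluminium coordination, ionisation to the aryl-stabilised oxocarbenium ion, hydride delivery) should give the same monoether from either C–O bond because of the C2 symmetry, with both stereocentres retained.

**Step 5**
Reactants: 7 (2R,3R)-3-({2,4-bis[(tert-butyldimethylsilyl)oxy]-5-methylphenyl}methoxy)butan-2-ol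
Product: 8 1-({[(2R,3S)-3-bromobutan-2-yl]oxy}methyl)-2,4-bis[(tert-butyldimethylsilyl)oxy]-5-methylbenzene
Conditions: PPh3, CBr4, CH2Cl2, 0 °C
Reagents that add atoms: carbon tetrabromide (BrC(Br)(Br)Br)
Why: In the Appel reaction bromide displaces the oxyphosphonium group by SN2 with inversion, turning the (R)-carbinol into the (S)-bromide, so that the second inversion in step 6 ends in the trans-3,4-dimethyl pattern.

**Step 6**
Reactants: 8 1-({[(2R,3S)-3-bromobutan-2-yl]oxy}methyl)-2,4-bis[(tert-butyldimethylsilyl)oxy]-5-methylbenzene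
Product: 10 (3R,4S)-6-hydroxy-3,4,9-trimethyl-2-oxaspiro[4.5]deca-6,9-dien-8-one, via bromo bisphenolate 9 (not isolated)
Conditions: n-Bu4NF (2.2 equiv), THF/t-BuOH, 0 → 40 °C; then 1 M HCl
Reagents that add atoms: none
Why: Fluoride frees the resorcinolate, whose carbon para to O6 and ortho to O8 (C8a) should displace the secondary bromide in a 5-exo-tet ipso-alkylation (Winstein Ar1-5 participation) with inversion to give (4S); the hydrogen-bonding cosolvent and the five- against seven-membered ring size favour C- over O-alkylation, and the new spiro centre needs no control.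

**Step 7**
Reactants: 10 (3R,4S)-6-hydroxy-3,4,9-trimethyl-2-oxaspiro[4.5]deca-6,9-dien-8-one
Product: 11 (3R,4S)-3,4,5-trimethyl-3,4-dihydro-1H-2-benzopyran-6,8-diol
Conditions: CF3SO3H (2 equiv), (CF3)2CHOH, 0 → 40 °C
Reagents that add atoms: none
Why: O-protonation of the vinylogous acid 10 gives a dihydroxycyclohexadienyl cation with positive charge on C4a and C8, the two ring carbons next to the spiro carbon C8a; the C8a–C4 bond, held nearly perpendicular to the ring plane by the spiro fusion, shifts suprafacially to C4a and loss of the C4a proton restores the benzene ring. This is the dienone–phenol rearrangement, closest to the ring expansion of spiro[4.5]decadienones to tetralins and to the spiroindolenine shift of the Pictet–Spengler reaction. No ring is closed by a cyclisation in the Baldwin sense: the five-membered ether ring (C8a, C1, O2, C3, C4) becomes the six-membered pyran (C8a, C1, O2, C3, C4, C4a) by a 1,2-shift. No stereocentre is created: C4 migrates with retention because the new bond forms on the face where the old one breaks, C3 is a spectator, and the spiro centre is erased so both epimers of 10 converge. The step needs C4 to migrate instead of C1 and needs C1 not to leave: C4 is a secondary alkyl carbon, whereas C1 is a primary carbon bearing O2, which lowers its migratory aptitude inductively as in related cationic 1,2-shifts, and heterolysis of C8a–C1 to an oxocarbenium ion would be the reverse of a 5-endo-trig closure for which the O2 lone pairs are misaligned. Migration towards C8 should be unproductive and reversible because C8 carries OH and no hydrogen, so only the shift to C4a can end in aromatisation.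

**Step 8**
Reactants: 11 (3R,4S)-3,4,5-trimethyl-3,4-dihydro-1H-2-benzopyran-6,8-diol
Product: 12 (3R,4S)-6-hydroxy-3,4,5-trimethyl-3,4-dihydro-8H-2-benzopyran-8-one
Conditions: DDQ (1.05 equiv), dry 1,4-dioxane, rt
Reagents that add atoms: none
Why: DDQ dehydrogenation should abstract hydride from C1, the benzylic ether carbon ortho and para to the two hydroxyls, and the oxocarbenium ion then loses a phenolic proton to give the quinone methide without touching C3 or C4.

**Step 9**
Reactants: 11 (3R,4S)-3,4,5-trimethyl-3,4-dihydro-1H-2-benzopyran-6,8-diol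
Product: 13 (3R,4S)-7-[(dimethylamino)methyl]-3,4,5-trimethyl-3,4-dihydro-1H-2-benzopyran-6,8-diol
Conditions: Me2NCH2NMe2 (1.2 equiv), 1,4-dioxane, rt
Reagents that add atoms: N,N,N',N'-tetramethylmethanediamine (CN(C)CN(C)C)
Why: The phenolic Mannich reaction can only occur at C7, the one free ring carbon, which is activated by both ortho hydroxyls.

**Step 10**
Reactants: 12 (3R,4S)-6-hydroxy-3,4,5-trimethyl-3,4-dihydro-8H-2-benzopyran-8-one; 13 (3R,4S)-7-[(dimethylamino)methyl]-3,4,5-trimethyl-3,4-dihydro-1H-2-benzopyran-6,8-diol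
Product: 15 (3R,4S)-7-{[(3R,4S)-6,8-dihydroxy-3,4,5-trimethyl-3,4-dihydro-1H-2-benzopyran-7-yl]methyl}-6-hydroxy-3,4,5-trimethyl-3,4-dihydro-8H-2-benzopyran-8-one, via ortho-quinone methide 14 (not isolated)
Conditions: 1,4-dioxane, 80 °C, N2 stream
Reagents that add atoms: none
Why: Thermal loss of dimethylamine from the ortho-hydroxybenzylamine gives ortho-quinone methide 14, which C7 of the vinylogous acid 12 should attack at the methylene carbon (Michael addition) with rearomatisation of the right-hand ring; 13 has no free ring carbon, so that half cannot dimerise with itself.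

**Compound list**

1 | 4-methylbenzene-1,3-diol (4-methylresorcinol) | Cc1ccc(O)cc1O | starting material
2 | [(2,4-dihydroxy-5-methylphenyl)methylidene]dimethylammonium chloride (not isolated) | C[N+](C)=Cc1cc(C)c(O)cc1O.[Cl-] | intermediate
3 | 2,4-dihydroxy-5-methylbenzaldehyde | O=Cc1cc(C)c(O)cc1O | intermediate
4 | 2,4-bis[(tert-butyldimethylsilyl)oxy]-5-methylbenzaldehyde | O=Cc1cc(C)c(O[Si](C)(C)C(C)(C)C)cc1O[Si](C)(C)C(C)(C)C | intermediate
5 | (2R,3R)-butane-2,3-diol | C[C@@H](O)[C@@H](C)O | starting material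
6 | (4R,5R)-2-{2,4-bis[(tert-butyldimethylsilyl)oxy]-5-methylphenyl}-4,5-dimethyl-1,3-dioxolane | C[C@H]1OC(c2cc(C)c(O[Si](C)(C)C(C)(C)C)cc2O[Si](C)(C)C(C)(C)C)O[C@@H]1C | intermediate
7 | (2R,3R)-3-({2,4-bis[(tert-butyldimethylsilyl)oxy]-5-methylphenyl}methoxy)butan-2-ol | C[C@@H](O)[C@@H](C)OCc1cc(C)c(O[Si](C)(C)C(C)(C)C)cc1O[Si](C)(C)C(C)(C)C | intermediate
8 | 1-({[(2R,3S)-3-bromobutan-2-yl]oxy}methyl)-2,4-bis[(tert-butyldimethylsilyl)oxy]-5-methylbenzene | C[C@H](Br)[C@@H](C)OCc1cc(C)c(O[Si](C)(C)C(C)(C)C)cc1O[Si](C)(C)C(C)(C)C | intermediate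
9 | 4-({[(2R,3S)-3-bromobutan-2-yl]oxy}methyl)-6-methylbenzene-1,3-diol, present as its phenolate (not isolated) | C[C@H](Br)[C@@H](C)OCc1cc(C)c(O)cc1O | intermediate
10 | (3R,4S)-6-hydroxy-3,4,9-trimethyl-2-oxaspiro[4.5]deca-6,9-dien-8-one, either configuration at the spiro carbon | C[C@@H]1[C@@H](C)OCC12C=C(C)C(=O)C=C2O | intermediate
11 | (3R,4S)-3,4,5-trimethyl-3,4-dihydro-1H-2-benzopyran-6,8-diol | Cc1c(O)cc(O)c2c1[C@H](C)[C@@H](C)OC2 | intermediate
12 | (3R,4S)-6-hydroxy-3,4,5-trimethyl-3,4-dihydro-8H-2-benzopyran-8-one (quinone methide) | CC1=C2C(=CO[C@H](C)[C@H]2C)C(=O)C=C1O | intermediate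
13 | (3R,4S)-7-[(dimethylamino)methyl]-3,4,5-trimethyl-3,4-dihydro-1H-2-benzopyran-6,8-diol | Cc1c(O)c(CN(C)C)c(O)c2c1[C@H](C)[C@@H](C)OC2 | intermediate
14 | (3R,4S)-8-hydroxy-3,4,5-trimethyl-7-methylidene-3,4-dihydro-1H-2-benzopyran-6(7H)-one (not isolated) | C=C1C(=O)C(C)=C2C(=C1O)CO[C@H](C)[C@H]2C | intermediate
15 | (3R,4S)-7-{[(3R,4S)-6,8-dihydroxy-3,4,5-trimethyl-3,4-dihydro-1H-2-benzopyran-7-yl]methyl}-6-hydroxy-3,4,5-trimethyl-3,4-dihydro-8H-2-benzopyran-8-one | CC1=C2C(=CO[C@H](C)[C@H]2C)C(=O)C(Cc2c(O)c(C)c3c(c2O)CO[C@H](C)[C@H]3C)=C1O | target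

**Count.** Total steps: 10. Longest linear sequence: 9 (steps 1–7, then step 8 or 9, then step 10).

**Steps most likely to fail**

Step 7. The 1,2-shift of C4 may be outrun by migration or heterolytic loss of the oxymethylene carbon C1, or it may stall because two free oxygen donors over-stabilise the starting cation. The fallback sets out from 10 and comes back at 11, and it changes the species that rearranges. Ac2O with catalytic H2SO4 (0 °C → rt) acetylates both oxygens of 10, so the shift takes place in a diacetoxy-substituted cation with weak donors, under the classical dienone–phenol conditions. This should give (3R,4S)-3,4,5-trimethyl-3,4-dihydro-1H-2-benzopyran-6,8-diyl diacetate F1. Methanolysis with K2CO3 in MeOH at rt then frees 11.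

Step 6. The resorcinolate may alkylate on oxygen (O8, seven-membered ring) or lose HBr by E2 instead of closing through C8a. The fallback sets out from 3 and comes back at 10, and it keeps O8 capped during the closure.
- TBSCl (1 equiv) with imidazole in CH2Cl2 at 0 °C should silylate only the hydroxyl para to the formyl group, giving 4-[(tert-butyldimethylsilyl)oxy]-2-hydroxy-5-methylbenzaldehyde F2.
- TIPSOTf with 2,6-lutidine then gives 4-[(tert-butyldimethylsilyl)oxy]-5-methyl-2-[(triisopropylsilyl)oxy]benzaldehyde F3.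
- Acetalisation with 5, opening with i-Bu2AlH and Appel bromination, as in steps 3 to 5, give (4R,5R)-2-{4-[(tert-butyldimethylsilyl)oxy]-5-methyl-2-[(triisopropylsilyl)oxy]phenyl}-4,5-dimethyl-1,3-dioxolane F4, then (2R,3R)-3-({4-[(tert-butyldimethylsilyl)oxy]-5-methyl-2-[(triisopropylsilyl)oxy]phenyl}methoxy)butan-2-ol F5, then {4-({[(2R,3S)-3-bromobutan-2-yl]oxy}methyl)-2-methyl-5-[(triisopropylsilyl)oxy]phenoxy}(tert-butyl)dimethylsilane F6.
- K2CO3 in MeOH should cleave only the aryl TBS ether. The resulting 4-({[(2R,3S)-3-bromobutan-2-yl]oxy}methyl)-2-methyl-5-[(triisopropylsilyl)oxy]phenol F7 closes as its phenolate through C8a to (3R,4S)-3,4,9-trimethyl-6-[(triisopropylsilyl)oxy]-2-oxaspiro[4.5]deca-6,9-dien-8-one F8.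
- The vinylogous silyl ester of F8 is hydrolysed in the acidic work-up to 10.

Step 10. The liberated dimethylamine may add reversibly to C1 of 12, and 12 may condense with itself (C7 of one molecule on C1 of another) at the temperature needed to expel the amine. The fallback sets out from 11 and comes back at 15, and it generates 14 without amine at room temperature.
- Vilsmeier–Haack formylation of 11 (POCl3, DMF; then H2O) should give (3R,4S)-6,8-dihydroxy-3,4,5-trimethyl-3,4-dihydro-1H-2-benzopyran-7-carbaldehyde F9.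
- NaBH4 in MeOH at 0 °C gives (3R,4S)-7-(hydroxymethyl)-3,4,5-trimethyl-3,4-dihydro-1H-2-benzopyran-6,8-diol F10.
- F10 and 12 in (CF3)2CHOH at rt: the 2,6-dihydroxybenzyl alcohol loses water to 14, which C7 of 12 captures to give 15.

**Further compounds**

F1 | step 7 | (3R,4S)-3,4,5-trimethyl-3,4-dihydro-1H-2-benzopyran-6,8-diyl diacetate | Cc1c(OC(C)=O)cc(OC(C)=O)c2c1[C@H](C)[C@@H](C)OC2
F2 | step 6 | 4-[(tert-butyldimethylsilyl)oxy]-2-hydroxy-5-methylbenzaldehyde | O=Cc1cc(C)c(O[Si](C)(C)C(C)(C)C)cc1O
F3 | step 6 | 4-[(tert-butyldimethylsilyl)oxy]-5-methyl-2-[(triisopropylsilyl)oxy]benzaldehyde | O=Cc1cc(C)c(O[Si](C)(C)C(C)(C)C)cc1O[Si](C(C)C)(C(C)C)C(C)C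
F4 | step 6 | (4R,5R)-2-{4-[(tert-butyldimethylsilyl)oxy]-5-methyl-2-[(triisopropylsilyl)oxy]phenyl}-4,5-dimethyl-1,3-dioxolane | C[C@H]1OC(c2cc(C)c(O[Si](C)(C)C(C)(C)C)cc2O[Si](C(C)C)(C(C)C)C(C)C)O[C@@H]1C
F5 | step 6 | (2R,3R)-3-({4-[(tert-butyldimethylsilyl)oxy]-5-methyl-2-[(triisopropylsilyl)oxy]phenyl}methoxy)butan-2-ol | C[C@@H](O)[C@@H](C)OCc1cc(C)c(O[Si](C)(C)C(C)(C)C)cc1O[Si](C(C)C)(C(C)C)C(C)C
F6 | step 6 | {4-({[(2R,3S)-3-bromobutan-2-yl]oxy}methyl)-2-methyl-5-[(triisopropylsilyl)oxy]phenoxy}(tert-butyl)dimethylsilane | C[C@H](Br)[C@@H](C)OCc1cc(C)c(O[Si](C)(C)C(C)(C)C)cc1O[Si](C(C)C)(C(C)C)C(C)C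
F7 | step 6 | 4-({[(2R,3S)-3-bromobutan-2-yl]oxy}methyl)-2-methyl-5-[(triisopropylsilyl)oxy]phenol | C[C@H](Br)[C@@H](C)OCc1cc(C)c(O)cc1O[Si](C(C)C)(C(C)C)C(C)C
F8 | step 6 | (3R,4S)-3,4,9-trimethyl-6-[(triisopropylsilyl)oxy]-2-oxaspiro[4.5]deca-6,9-dien-8-one | C[C@@H]1[C@@H](C)OCC12C=C(C)C(=O)C=C2O[Si](C(C)C)(C(C)C)C(C)C
F9 | step 10 | (3R,4S)-6,8-dihydroxy-3,4,5-trimethyl-3,4-dihydro-1H-2-benzopyran-7-carbaldehyde | Cc1c(O)c(C=O)c(O)c2c1[C@H](C)[C@@H](C)OC2
F10 | step 10 | (3R,4S)-7-(hydroxymethyl)-3,4,5-trimethyl-3,4-dihydro-1H-2-benzopyran-6,8-diol | Cc1c(O)c(CO)c(O)c2c1[C@H](C)[C@@H](C)OC2
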